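**Retrosynthetic overview**

1. The aryl sulfate is placed on the only free phenol; an allyl ether (second phenol) and an aldehyde (future CH2OH) are unmasked together in the last step.
2. The aryl-CH2–alkene bond comes from a nickel-catalysed reductive coupling of a benzylic chloride (built from catechol) with the enol triflate of a cis-decalone; the triflate fixes the tetrasubstituted alkene.
3. Ring A is closed onto ring B by intramolecular enolate alkylation, which gives the cis ring fusion and the angular methyl.
4. Key step: a radical (HAT) Markovnikov hydroalkylation of an isopropenyl group with 1-chloro-3-iodopropane makes the gem-dimethyl quaternary carbon and brings in the three-carbon tether.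
5. Absolute configuration comes from one copper-catalysed asymmetric conjugate addition to 2-methylcyclohex-2-en-1-one; ring order: ring B (bought), then ring A, then the arene is attached.

Assumption: the SMILES is read as the cis-fused decalin (4aR,8aS; angular methyl and ring-fusion hydrogen on the same face), and the product is delivered as the free hydrogen sulfate drawn.

**Route**

Step 1
Reactants: 1 2-methylcyclohex-2-en-1-one; 2 isopropenylmagnesium bromide
Product: 3 (3S)-2-methyl-3-(prop-1-en-2-yl)cyclohexan-1-one (C2 epimer mixture)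
Conditions: Cu(OTf)2 (3 mol %), chiral hydroxyalkyl imidazolinium salt (NHC precursor, 4 mol %, the enantiomer that gives 3S), Et2O, −30 °C; then 1 M HCl, 0 °C
Reagents that add atoms: none
Why: Copper-catalysed asymmetric conjugate addition of an alkenyl Grignard reagent, in which the chiral NHC–copper complex delivers the isopropenyl group to one face of the enone and sets C3 as S (the future C4a), while C2 stays an epimer mixture because it is re-enolised and set in step 3.

Step 2
Reactants: 3 (3S)-2-methyl-3-(prop-1-en-2-yl)cyclohexan-1-one; 4 1-chloro-3-iodopropane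
Product: 5 (3S)-3-(5-chloro-2-methylpentan-2-yl)-2-methylcyclohexan-1-one
Conditions: Mn(dpm)3 (20 mol %), Ni(acac)2 (5 mol %), PhSiH3 (2 equiv), K2CO3, HFIP (additive), 1,2-dichloroethane/propylene carbonate, rt
Reagents that add atoms: none
Why: HAT-initiated Markovnikov hydroalkylation under manganese/nickel dual catalysis (the key step), in which the manganese hydride transfers a hydrogen atom to the CH2 of the isopropenyl group and the tertiary radical is captured by nickel and joined to the carbon of the C–I bond, creating the gem-dimethyl quaternary carbon while the ketone, the C–Cl bond and the C3 stereocentre are untouched.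

Step 3
Reactants: 5 (3S)-3-(5-chloro-2-methylpentan-2-yl)-2-methylcyclohexan-1-one
Product: 6 (4aR,8aS)-5,5,8a-trimethyloctahydronaphthalen-1(2H)-one
Conditions: KOtBu (1.2 equiv), NaI (10 mol %), THF/t-BuOH, 0 °C → 45 °C, high dilution
Reagents that add atoms: none
Why: Intramolecular enolate C-alkylation (6-exo-tet) through the more substituted potassium enolate, the only one that can reach the chloride, where the tether hangs from C3 so the new bond forms on the face of that tether and the angular methyl ends cis to the ring-fusion hydrogen, setting C8a as S in a cis-decalin.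

Step 4
Reactants: 6 (4aR,8aS)-5,5,8a-trimethyloctahydronaphthalen-1(2H)-one
Product: 8 (4aR,8aS)-2,5,5,8a-tetramethyloctahydronaphthalen-1(2H)-one (C2 epimer mixture), via lithium enolate 7 (not isolated)
Conditions: LDA (1.1 equiv), THF, −78 °C; MeI, −78 → 0 °C
Reagents that add atoms: iodomethane, CI
Why: Kinetic enolate alkylation, which is regiochemically unambiguous because C8a is quaternary so only C2 can be deprotonated, and whose new C2 centre is irrelevant because it becomes sp2 in step 5.

Step 5
Reactants: 8 (4aR,8aS)-2,5,5,8a-tetramethyloctahydronaphthalen-1(2H)-one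
Product: 10 (4aR,8aS)-2,5,5,8a-tetramethyl-3,4,4a,5,6,7,8,8a-octahydronaphthalen-1-yl trifluoromethanesulfonate, via potassium enolate 9 (not isolated)
Conditions: KHMDS (1.3 equiv), THF, −78 → 0 °C; PhNTf2, −78 °C → rt; then aq. NH4Cl
Reagents that add atoms: N-phenylbis(trifluoromethanesulfonimide), O=S(=O)(N(c1ccccc1)S(=O)(=O)C(F)(F)F)C(F)(F)F
Why: Enol triflate formation, in which the only possible enolate (C1=C2) is O-sulfonylated and thereby fixes the later tetrasubstituted double bond between the methyl-bearing carbon and the carbon next to the quaternary centre.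

Step 6
Reactants: 11 catechol
Product: 12 2-(prop-2-en-1-yloxy)phenol
Conditions: allyl bromide (1.0 equiv), K2CO3 (1.0 equiv), acetone, reflux, catechol in 1.5-fold excess
Reagents that add atoms: allyl bromide, C=CCBr
Why: Williamson mono-etherification, in which excess catechol and one equivalent of base favour the mono-allyl ether, which is separated from a little bis-ether.

Step 7
Reactants: 12 2-(prop-2-en-1-yloxy)phenol
Product: 13 4-bromo-2-(prop-2-en-1-yloxy)phenol
Conditions: NBS (1.0 equiv), MeCN, −20 → 0 °C
Reagents that add atoms: N-bromosuccinimide, O=C1CCC(=O)N1Br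
Why: Electrophilic aromatic bromination, in which the free hydroxyl is the stronger director so substitution goes para to it and the allyl double bond is left alone at low temperature.

Step 8
Reactants: 13 4-bromo-2-(prop-2-en-1-yloxy)phenol
Product: 15 4-hydroxy-3-(prop-2-en-1-yloxy)benzaldehyde, via dilithiated phenoxide 14 (not isolated)
Conditions: n-BuLi (2.2 equiv), THF, −78 °C; DMF, −78 → 0 °C; then 1 M HCl
Reagents that add atoms: N,N-dimethylformamide, CN(C)C=O
Why: Bromine–lithium exchange on the lithium phenoxide followed by formylation, in which the first equivalent of n-BuLi removes the phenol proton, the second exchanges the bromine, and DMF traps the aryllithium to give the aldehyde after acid hydrolysis.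

Step 9
Reactants: 15 4-hydroxy-3-(prop-2-en-1-yloxy)benzaldehyde
Product: 16 3-(chloromethyl)-4-hydroxy-5-(prop-2-en-1-yloxy)benzaldehyde
Conditions: paraformaldehyde (1.5 equiv), conc. aq. HCl, rt, 24 h
Reagents that add atoms: formaldehyde (as paraformaldehyde), C=O; hydrogen chloride, Cl
Why: Blanc chloromethylation, which stops after one substitution because the aldehyde deactivates the ring and which goes to the only free position ortho to the hydroxyl (the para position holds the aldehyde), as in the known chloromethylation of vanillin.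

Step 10
Reactants: 10 (4aR,8aS)-2,5,5,8a-tetramethyl-3,4,4a,5,6,7,8,8a-octahydronaphthalen-1-yl trifluoromethanesulfonate; 16 3-(chloromethyl)-4-hydroxy-5-(prop-2-en-1-yloxy)benzaldehyde
Product: 17 3-{[(4aR,8aS)-2,5,5,8a-tetramethyl-3,4,4a,5,6,7,8,8a-octahydronaphthalen-1-yl]methyl}-4-hydroxy-5-(prop-2-en-1-yloxy)benzaldehyde
Conditions: NiBr2·glyme (10 mol %), 4,4′-di-tert-butyl-2,2′-bipyridine (12 mol %), manganese powder (3 equiv), NaI (0.5 equiv), DMA, 25 °C, 16 (1.5 equiv)
Reagents that add atoms: none
Why: Nickel-catalysed reductive cross-electrophile coupling, in which the benzylic radical from the chloride is captured by the alkenylnickel species from the triflate, joining the benzylic carbon to the triflate-bearing alkene carbon without moving the double bond under neutral conditions that the free phenol, the aldehyde and both stereocentres should survive.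

Step 11
Reactants: 17 3-{[(4aR,8aS)-2,5,5,8a-tetramethyl-3,4,4a,5,6,7,8,8a-octahydronaphthalen-1-yl]methyl}-4-hydroxy-5-(prop-2-en-1-yloxy)benzaldehyde
Product: 18 sodium 2-{[(4aR,8aS)-2,5,5,8a-tetramethyl-3,4,4a,5,6,7,8,8a-octahydronaphthalen-1-yl]methyl}-4-formyl-6-(prop-2-en-1-yloxy)phenyl sulfate
Conditions: SO3·pyridine (5 equiv), pyridine, 50 °C; then aq. NaHCO3, reverse-phase purification
Reagents that add atoms: sulfur trioxide pyridine complex, [O-]S(=O)(=O)[n+]1ccccc1; sodium hydrogen carbonate, [Na+].OC([O-])=O
Why: O-sulfation of a phenol with the sulfur trioxide–pyridine complex, which can only occur at the phenol next to the benzylic carbon because it is the only hydroxyl in the molecule, and bicarbonate gives the stable sodium salt.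

Step 12
Reactants: 18 sodium 2-{[(4aR,8aS)-2,5,5,8a-tetramethyl-3,4,4a,5,6,7,8,8a-octahydronaphthalen-1-yl]methyl}-4-formyl-6-(prop-2-en-1-yloxy)phenyl sulfate
Product: 20 2-{[(4aR,8aS)-2,5,5,8a-tetramethyl-3,4,4a,5,6,7,8,8a-octahydronaphthalen-1-yl]methyl}-6-hydroxy-4-(hydroxymethyl)phenyl hydrogen sulfate, via sodium salt 19 (not isolated)
Conditions: Pd(PPh3)4 (5 mol %), NaBH4 (4 equiv), THF/MeOH, 0 °C → rt; then Dowex 50W (H+ form), H2O/MeOH, 0 °C, freeze-drying
Reagents that add atoms: none
Why: Palladium-catalysed deallylation with hydride as the allyl acceptor (Tsuji–Trost type) and borohydride reduction of the aldehyde in one flask, both under basic conditions that an aryl sulfate, the tetrasubstituted alkene and the stereocentres survive, followed by cold ion exchange to the free hydrogen sulfate.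

**Compound list**

1 | 2-methylcyclohex-2-en-1-one | CC1=CCCCC1=O | starting material
2 | isopropenylmagnesium bromide | CC(=C)[Mg]Br | starting material
3 | (3S)-2-methyl-3-(prop-1-en-2-yl)cyclohexan-1-one (C2 epimers) | O=C1CCC[C@H](C(C)=C)C1C | intermediate
4 | 1-chloro-3-iodopropane | ClCCCI | starting material
5 | (3S)-3-(5-chloro-2-methylpentan-2-yl)-2-methylcyclohexan-1-one | O=C1CCC[C@H](C(C)(C)CCCCl)C1C | intermediate
6 | (4aR,8aS)-5,5,8a-trimethyloctahydronaphthalen-1(2H)-one (cis-fused) | O=C1CCC[C@@H]2C(C)(C)CCC[C@]12C | intermediate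
7 | lithium enolate of 6 | [Li]OC1=CCC[C@@H]2C(C)(C)CCC[C@]12C | intermediate
8 | (4aR,8aS)-2,5,5,8a-tetramethyloctahydronaphthalen-1(2H)-one (C2 epimers) | O=C1C(C)CC[C@@H]2C(C)(C)CCC[C@]12C | intermediate
9 | potassium enolate of 8 | [K]OC1=C(C)CC[C@@H]2C(C)(C)CCC[C@]12C | intermediate
10 | (4aR,8aS)-2,5,5,8a-tetramethyl-3,4,4a,5,6,7,8,8a-octahydronaphthalen-1-yl trifluoromethanesulfonate | CC1=C(OS(=O)(=O)C(F)(F)F)[C@@]2(C)CCCC(C)(C)[C@H]2CC1 | intermediate
11 | catechol | Oc1ccccc1O | starting material
12 | 2-(prop-2-en-1-yloxy)phenol | C=CCOc1ccccc1O | intermediate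
13 | 4-bromo-2-(prop-2-en-1-yloxy)phenol | C=CCOc1cc(Br)ccc1O | intermediate
14 | lithium 4-lithio-2-(prop-2-en-1-yloxy)phenoxide | C=CCOc1cc([Li])ccc1O[Li] | intermediate
15 | 4-hydroxy-3-(prop-2-en-1-yloxy)benzaldehyde | C=CCOc1cc(C=O)ccc1O | intermediate
16 | 3-(chloromethyl)-4-hydroxy-5-(prop-2-en-1-yloxy)benzaldehyde | C=CCOc1cc(C=O)cc(CCl)c1O | intermediate
17 | 3-{[(4aR,8aS)-2,5,5,8a-tetramethyl-3,4,4a,5,6,7,8,8a-octahydronaphthalen-1-yl]methyl}-4-hydroxy-5-(prop-2-en-1-yloxy)benzaldehyde | CC1=C(Cc2cc(C=O)cc(OCC=C)c2O)[C@@]2(C)CCCC(C)(C)[C@H]2CC1 | intermediate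
18 | sodium 2-{[(4aR,8aS)-2,5,5,8a-tetramethyl-3,4,4a,5,6,7,8,8a-octahydronaphthalen-1-yl]methyl}-4-formyl-6-(prop-2-en-1-yloxy)phenyl sulfate | CC1=C(Cc2cc(C=O)cc(OCC=C)c2OS(=O)(=O)[O-])[C@@]2(C)CCCC(C)(C)[C@H]2CC1.[Na+] | intermediate
19 | sodium 2-{[(4aR,8aS)-2,5,5,8a-tetramethyl-3,4,4a,5,6,7,8,8a-octahydronaphthalen-1-yl]methyl}-6-hydroxy-4-(hydroxymethyl)phenyl sulfate | CC1=C(Cc2cc(CO)cc(O)c2OS(=O)(=O)[O-])[C@@]2(C)CCCC(C)(C)[C@H]2CC1.[Na+] | intermediate
20 | 2-{[(4aR,8aS)-2,5,5,8a-tetramethyl-3,4,4a,5,6,7,8,8a-octahydronaphthalen-1-yl]methyl}-6-hydroxy-4-(hydroxymethyl)phenyl hydrogen sulfate | CC1=C(Cc2cc(CO)cc(O)c2OS(=O)(=O)O)[C@@]2(C)CCCC(C)(C)[C@H]2CC1 | target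

**Step count and risks**

Total steps: 12. Longest linear sequence: 8 (steps 1–5, then 10–12); the arene branch is steps 6–9.

Most likely to fail, in this order:

Step 10 (coupling of a very hindered tetrasubstituted triflate; the free phenol and the allyl ether sit next to low-valent nickel). The fallback sets out from 10 and swaps the radical nickel step for a two-electron palladium cycle in which the alkene carbon is the nucleophile. Pd(PPh3)4, LiCl and hexamethylditin in dioxane at 80 °C convert the triflate into trimethyl[(4aR,8aS)-2,5,5,8a-tetramethyl-3,4,4a,5,6,7,8,8a-octahydronaphthalen-1-yl]stannane F1. A base-free Stille coupling of F1 with 16 (Pd2(dba)3, tri(2-furyl)phosphine, NMP, 60 °C) then gives 17, where the route is rejoined.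

Step 2 (the nickel may reduce the iodide or the tertiary radical may simply be hydrogenated). The fallback sets out from 3 and avoids the nickel cross-coupling. A HAT allyl transfer (Fe(acac)3, PhSiH3, allyl phenyl sulfone, EtOH, 60 °C; addition of the tertiary radical to the sulfone and loss of the sulfonyl radical) gives (3S)-2-methyl-3-(2-methylpent-4-en-2-yl)cyclohexan-1-one F2. Radical anti-Markovnikov addition of HBr (HBr gas, dibenzoyl peroxide cat., pentane, 0 °C) gives (3S)-3-(5-bromo-2-methylpentan-2-yl)-2-methylcyclohexan-1-one F3. KOtBu in THF/t-BuOH then closes ring A as in step 3, and the route is rejoined at 6.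

Step 1 (enantioselectivity of an alkenyl Grignard addition to an α-substituted enone is uncertain). The fallback sets out from 2 and uses commercial cyclohex-2-en-1-one (seven non-hydrogen atoms) in place of 1. The stereo-defining addition is thus moved to the best-precedented enone class (CuBr·SMe2, Josiphos-type ferrocenyl diphosphine, t-BuOMe, −75 °C) and gives the enolate bromomagnesium (3S)-3-(prop-1-en-2-yl)cyclohex-1-en-1-olate F4. F4 is methylated in the same flask (MeI, DMPU, −30 °C → rt) to give 3, mainly as its 2,3-trans epimer, where the route is rejoined.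

**Further compounds**

F1 | step 10 | trimethyl[(4aR,8aS)-2,5,5,8a-tetramethyl-3,4,4a,5,6,7,8,8a-octahydronaphthalen-1-yl]stannane | CC1=C([Sn](C)(C)C)[C@@]2(C)CCCC(C)(C)[C@H]2CC1
F2 | step 2 | (3S)-2-methyl-3-(2-methylpent-4-en-2-yl)cyclohexan-1-one | O=C1CCC[C@H](C(C)(C)CC=C)C1C
F3 | step 2 | (3S)-3-(5-bromo-2-methylpentan-2-yl)-2-methylcyclohexan-1-one | O=C1CCC[C@H](C(C)(C)CCCBr)C1C
F4 | step 1 | bromomagnesium (3S)-3-(prop-1-en-2-yl)cyclohex-1-en-1-olate | Br[Mg]OC1=C[C@@H](C(C)=C)CCC1
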